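Begin at the late end of the two earlier runs, printed here with the three new flasks and what is asked of them.

| flask | substrate | solid reagent | remark | time |
|---|---|---|---|---|
| winter | 0.13 M (in portions, 3) | 1.5 equiv | run made earlier; portions every 0.60 h |  |
| noon | 0.30 M (in portions, 3) | 1.5 equiv | run made earlier; portions every 0.60 h |  |
| teal | 0.20 M (in portions, 3) | 1.50 equiv | the portions of substrate follow each other after 0.60 h, the first at the start | 6.0 h |
| amber | 0.20 M (in portions, 3) | 1.50 equiv | the portions of substrate follow each other after 2.0 h, the first at the start | 6.0 h |
| red | 0.20 M (in portions, 3) | 1.50 equiv | the portions of substrate follow each other after 6.0 h, the first at the start | 6.0 h |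

- winter (time / h: mono adduct / %, substrate / %): 0.417: 0.3, 32.2; 1.00: 2.8, 62.0; 2.00: 6.5, 88.7; 3.00: 9.8, 80.0; 4.00: 12.0, 74.6; 6.00: 14.5, 61.3; 8.00: 14.7, 51.0
- noon (time / h: mono adduct / %, substrate / %): 1.00: 2.2, 62.7; 2.00: 6.4, 89.3; 3.00: 8.6, 82.2; 4.00: 11.2, 74.9; 5.00: 13.0, 70.0; 6.00: 13.9, 63.9; 8.00: 15.7, 54.2

(each reading ± 0.5 percentage points)

- as a solid, counted per litre of solution: solid reagent
- reactions considered so far: substrate + coupling partner -> mono adduct; substrate + coupling partner -> other mono adduct; coupling partner + mono adduct -> bis adduct; coupling partner + other mono adduct -> bis adduct; solid reagent <-> coupling partner; 2 coupling partner -> homo dimer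
- at the start none of the solid reagent is in solution
- percentages count the whole charge, also what has not yet gone in
- "hardly changes" means that all values lie within two and a half points (for a concentration: within two and a half percent of the largest)

1. amount of mono adduct at the end, in percent of the substrate charged for teal, amber, red, in this order
2. the course of these numbers from the first flask to the last (rises all the way / hardly changes / falls all the way / falls, then rises / rises, then falls)

In the winter run, mono adduct goes from 14.5% at 6.00 h to 14.7% at 8.00 h. That step of 0.2 percentage points stands against a scatter of 0.5 points, so you can take winter mono adduct near 8.00 h to be at its crest, made as fast as it is used. The percent curves at 0.13 M and 0.30 M nearly coincide, so I take the making and using of mono adduct and the loss of substrate as pseudo-first-order at a steady [coupling partner]. Making and using both take that same partner, so it cancels. The crest ratio, [mono adduct]/[substrate] at the crest and thus the making constant over the using constant, reads 0.288. The noon run, whose mono adduct still rises by 1.8 points over the same step, reads 0.290, so the crest stays an estimate.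

Next, the winter substrate falls from 88.7% at 2.00 h to 51.0% at 8.00 h, a loss constant of 0.0922 h⁻¹.

For the making constant, my first pass divides the rise of mono adduct from 2.00 h to 4.00 h by the substrate between them, 80.0%. This gives 0.0344 h⁻¹, and the crest ratio then makes the using constant 0.119 h⁻¹. With f the making constant, u the using constant and k the loss constant, a portion of age t holds the share f/(u−k)·(e^(−kt)−e^(−ut)) of itself as mono adduct, which at 6.0 h comes to 10.9%. The winter reading at 6.00 h, with its later portions younger, is higher at 14.5%, so this link is weak: the rise is net of use.

Put the use back in. The rise equals f([substrate] − [mono adduct]/crest ratio), which gives 0.0598 h⁻¹ and a using constant of 0.207 h⁻¹. The share now crests at age 7.04 h, later than 6.0 h, so in this reckoning older portions hold more up to that age. Averaging the ages gives 14.6% for teal and 12.3% for amber. Red, whose next portion comes at the end, gives 4.96%.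

The forecast reads 14.2%, 11.5%, 5%, falls all the way, on the ground that “Each portion then contributes independently”, and my amber stands higher.

The flasks give 14.6%, 12.3% and 5.07% for teal, amber and red: falls all the way.

    substrate + coupling partner → mono adduct (k = 9.30 × 10⁻⁴ L mol⁻¹ s⁻¹)
    substrate + coupling partner → other mono adduct (k = 5.10 × 10⁻⁴ L mol⁻¹ s⁻¹)
    coupling partner + mono adduct → bis adduct (k = 0.00310 L mol⁻¹ s⁻¹)
    coupling partner + other mono adduct → bis adduct (k = 1.20 × 10⁻⁴ L mol⁻¹ s⁻¹)
    solid reagent ⇌ coupling partner, rate k5*(cs5 - [coupling partner]) while solid is left; crystals form when [coupling partner] > cs5 (solubility = 19.0 mM, k = 0.00220 s⁻¹)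
    2 coupling partner → homo dimer (k = 9.40 × 10⁻⁵ L mol⁻¹ s⁻¹)

At 6.00 h the teal flask makes mono adduct 1.29 times as fast as it uses it. The crest ratio, times its 62.6% substrate and over its mono adduct, gives 1.23. The same reckoning on the red flask, with 19.2% substrate, gives 1.09.

(Readings and results stem from a simulated flask from invented constants; scatter was added.)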